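**Plan**
- Cuts: (i) the lower-unit C4–OH is traced back to a C4–S(aryl) group; (ii) the interflavanyl bond C4(upper)–C6(lower) is cut into a flavan C4 cation and a ring A nucleophile, so both halves come from one monomer; (iii) in that monomer ring C is cut at O1–C2 and C3–C4.
- Forward: a salicylaldehyde (future O1, C8a, C4a, C4) and a Z-enol ester of mandelic acid (future C2, C3, ring B) are condensed and ring C is closed in one operation. The monomer is then split into a 6-bromo electrophile and a 4-thio nucleophile, the two are joined C4→C6, and the helpers (mandelate, sulfur, bromine, benzyl) are removed.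
- Enabling feature: the ring A phenol oxygen O1, its ortho carbon C4a and the oxidised benzylic carbon C4 form a latent ortho-quinone methide (O1=C8a–C4a=C4). C3 and C4 both carry oxygen, which gives a two-point handle for a temporary tether. The para-oxygenated ring B makes the C2=C3 enol ester nucleophilic at C3.
- Stereochemistry: C2/C3 cis in both units comes from the Z alkene adding suprafacially; the absolute sense comes from the mandelate tether; every C4 centre is set by anti attack on the C4 cation next to the 3-oxygen (3,4-trans).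

Key step: step 3

Remark (assumption): the key cycloaddition passes through a chair-like exo (trans-fusing) array with the mandelate phenyl equatorial, and the mandelate enantiomer is chosen to deliver 8. The C4 configuration of the adduct is not relied on, because C4 is re-set by ionisation in steps 5, 6 and 8.

**Step 1**
Reactants: 1 2,3,4-trihydroxybenzaldehyde
Product: 2 3,4-bis(benzyloxy)-2-hydroxybenzaldehyde
Conditions: BnBr (2.1 equiv), Li2CO3, DMF, 50 °C
Reagents that add atoms: benzyl bromide, BrCc1ccccc1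
Why: Williamson etherification in which the 2-OH, hydrogen-bonded to the aldehyde and the least nucleophilic phenol, should stay free while O3 and O4 are benzylated by the weak base.

**Step 2**
Reactants: 3 1-(benzyloxy)-4-ethynylbenzene; 4 mandelic acid (the enantiomer that leads to the 2R,3R series)
Product: 5 (Z)-2-[4-(benzyloxy)phenyl]ethenyl 2-hydroxy-2-phenylacetate
Conditions: Ru(2-methylallyl)2(Ph2P(CH2)4PPh2) (2 mol%), toluene, 50 °C
Reagents that add atoms: none
Why: Ruthenium-catalysed anti-Markovnikov trans-addition of a carboxylic acid to a terminal alkyne (through a ruthenium vinylidene) should give the Z-enol ester, the carboxylic acid reacting in preference to the secondary hydroxyl and the mandelate centre staying untouched.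

**Step 3**
Reactants: 2 3,4-bis(benzyloxy)-2-hydroxybenzaldehyde; 5 (Z)-2-[4-(benzyloxy)phenyl]ethenyl 2-hydroxy-2-phenylacetate
Product: 8 (2R,3R,4S)-7,8-bis(benzyloxy)-2-[4-(benzyloxy)phenyl]chromane bridged from O3 to O4 by C(=O)–CH(Ph) (trans-fused 1,4-dioxan-2-one), via hemiacetal 6 (not isolated), via ortho-quinone methide ether 7 (not isolated)
Conditions: (PhO)2P(O)NHSO2CF3 (5 mol%), 5 Å molecular sieves, toluene (0.01 M), 0 °C → rt
Reagents that add atoms: none
Why: Proposed new method: the acid condenses the aldehyde of 2 with the α-hydroxyl of 5 to hemiacetal 6, which loses water with the help of the ortho phenol to give the 4-alkoxy ortho-quinone methide 7 (O1=C8a–C4a=C4), and the tethered Z-enol ester then adds across C4 and O1 in an inverse-electron-demand oxa-Diels–Alder reaction that forms C3–C4 and the O1–C2 bond. The closest known reaction types are the Brønsted-acid-catalysed condensation of salicylaldehydes with alkenyl alcohols to transient ortho-quinone methide ethers that cyclise by intramolecular [4+2] addition, and the N-triflylphosphoramide-catalysed [4+2] addition of ortho-quinone methides to styrenes. The pyran ring C closes as the six-membered oxa-[4+2] adduct, and the 1,4-dioxan-2-one closes in the same event as the tether ring of a type 1 intramolecular cycloaddition (four-atom tether O4–CH(Ph)–C(=O)–O3, exo mode, trans fusion). C2 and C3 should come out cis because the Z alkene adds suprafacially in a concerted asynchronous bond formation, C4 should come out trans to C3 because the tether sits exo in a chair-like array, and the absolute sense follows from the mandelate centre, whose phenyl stays equatorial on the forming dioxanone and so fixes the face of C4 that is attacked. The step needs regioselectivity (O1 to the benzylic carbon, C4 to the oxygen-bearing carbon), which the tether enforces and the para-benzyloxyphenyl group reinforces by making the acyloxy-bearing carbon the nucleophilic terminus, and it needs ring closure to outrun intermolecular addition, which high dilution secures.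

**Step 4**
Reactants: 8 cycloadduct
Product: 9 6-bromo derivative of 8
Conditions: NBS (1.05 equiv), NaHCO3, CH2Cl2, −40 → 0 °C, dark
Reagents that add atoms: N-bromosuccinimide, O=C1CCC(=O)N1Br
Why: Electrophilic aromatic bromination should go to C6 of ring A, the only free position para to O1 and ortho to the 7-benzyloxy group, and so blocks the nucleophilic carbon of the future upper unit.

**Step 5**
Reactants: 8 cycloadduct
Product: 10 (2R,3S,4S)-7,8-bis(benzyloxy)-2-[4-(benzyloxy)phenyl]-4-[(2,6-dimethylphenyl)sulfanyl]chroman-3-yl 2-hydroxy-2-phenylacetate (2,3-cis-3,4-trans)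
Conditions: 2,6-Me2C6H3SH (3 equiv), BF3·OEt2 (0.5 equiv), CH2Cl2, −78 → −30 °C
Reagents that add atoms: 2,6-dimethylbenzenethiol, Cc1cccc(C)c1S
Why: Lewis-acid thiolysis of a 4-alkoxyflavan (SN1): BF3 should ionise the benzylic C4–O4 bond (cation stabilised by O1 and the 7-benzyloxy group) and the thiol should add anti to the 3-acyloxy group, which gives the 3,4-trans thioether, frees the mandelate hydroxyl and erases the C4 configuration of 8.

**Step 6**
Reactants: 9 6-bromo cycloadduct; 10 4-thioether mandelate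
Product: 11 dimer bis-mandelate (upper C4 bonded to lower C6; 3-O-mandeloyl on each unit; Br at upper C6; arylsulfanyl at lower C4)
Conditions: BF3·OEt2 (0.5 equiv), CH2Cl2, −78 → −30 °C, the bromide added slowly to an equimolar amount of the thioether
Reagents that add atoms: none
Why: Friedel–Crafts-type flavan C4 arylation (the standard proanthocyanidin coupling), here an addition that keeps every atom of both partners: BF3 should ionise C4–O4 of 9 while the hindered aryl thioether of 10 stays inert to the hard Lewis acid, C6 of 10 (para to O1, ortho to O7) attacks the cation anti to the 3-acyloxy group to set the upper 3,4-trans centre, the proton lost from C6 ends on the mandelate hydroxyl freed by ring opening so that the Lewis acid turns over, and the bromine on 9 together with the 8-benzyloxy groups leaves no further nucleophilic ring carbon, so self-condensation and chain growth are excluded without an excess of either partner.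

**Step 7**
Reactants: 11 dimer bis-mandelate
Product: 12 dimer 3,3′-diol (hexabenzyl ether with upper 6-Br and lower 4-arylsulfanyl)
Conditions: K2CO3 (0.3 equiv), MeOH/THF, 0 °C → rt
Reagents that add atoms: none
Why: Base-catalysed transesterification should remove both activated α-hydroxy esters without touching the benzyl ethers, the thioether or the aryl bromide.

**Step 8**
Reactants: 12 dimer diol thioether
Product: 13 hexa-O-benzyl-6-bromo dimer with the lower 3,4-trans 3,4-diol
Conditions: AgOSO2CF3 (1.5 equiv), 2,6-di-tert-butylpyridine, THF/H2O (10:1), 0 °C, dark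
Reagents that add atoms: water, O
Why: Thiophilic activation (silver-assisted SN1 solvolysis of a 4-arylthioflavan): the silver ion should pull off the thiolate and water should add to the lower C4 cation anti to the pseudo-axial 3-OH to give the 3,4-trans 4-ol, the blocked C6 positions leaving water as the only competent nucleophile.

**Step 9**
Reactants: 13 hexa-O-benzyl-6-bromo dimer
Product: 14 (2R,3R,4S)-2-(4-hydroxyphenyl)-4-[(2R,3R,4S)-3,4,7,8-tetrahydroxy-2-(4-hydroxyphenyl)chroman-6-yl]chromane-3,7,8-triol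
Conditions: H2 (1 atm), Pd(OH)2/C, Et3N (3 equiv), THF/MeOH, rt, under argon on work-up
Reagents that add atoms: none
Why: Catalytic hydrogenolysis should cleave the six benzyl ethers and the aryl C–Br bond, while triethylamine takes up HBr and suppresses hydrogenolysis and ionisation of the benzylic 4-OH.

**Compound list**
1 | 2,3,4-trihydroxybenzaldehyde | O=Cc1ccc(O)c(O)c1O | starting material
2 | 3,4-bis(benzyloxy)-2-hydroxybenzaldehyde | O=Cc1ccc(OCc2ccccc2)c(OCc2ccccc2)c1O | intermediate
3 | 1-(benzyloxy)-4-ethynylbenzene | C#Cc1ccc(OCc2ccccc2)cc1 | starting material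
4 | mandelic acid, 2-hydroxy-2-phenylacetic acid (one enantiomer, drawn throughout without its configuration) | OC(C(=O)O)c1ccccc1 | starting material
5 | (Z)-2-[4-(benzyloxy)phenyl]ethenyl 2-hydroxy-2-phenylacetate | OC(C(=O)O/C=C\c1ccc(OCc2ccccc2)cc1)c1ccccc1 | intermediate
6 | hemiacetal of 2 with 5: (Z)-2-[4-(benzyloxy)phenyl]ethenyl 2-{[3,4-bis(benzyloxy)-2-hydroxyphenyl](hydroxy)methoxy}-2-phenylacetate, both epimers at the hemiacetal carbon | OC(OC(C(=O)O/C=C\c1ccc(OCc2ccccc2)cc1)c1ccccc1)c1ccc(OCc2ccccc2)c(OCc2ccccc2)c1O | intermediate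
7 | ortho-quinone methide ether: (Z)-2-[4-(benzyloxy)phenyl]ethenyl 2-{(E)-[4,5-bis(benzyloxy)-6-oxocyclohexa-2,4-dien-1-ylidene]methoxy}-2-phenylacetate | O=C(O/C=C\c1ccc(OCc2ccccc2)cc1)C(O/C=C1\C=CC(OCc2ccccc2)=C(OCc2ccccc2)C1=O)c1ccccc1 | intermediate
8 | cycloadduct: (2R,3R,4S)-7,8-bis(benzyloxy)-2-[4-(benzyloxy)phenyl]chromane-3,4-diol with O3 acylated and O4 alkylated by one C(=O)–CH(Ph) unit (trans-fused 3-phenyl-1,4-dioxan-2-one; 2,3-cis-3,4-trans) | O(Cc5ccccc5)c1ccc2c(c1OCc5ccccc5)O[C@H](c1ccc(OCc5ccccc5)cc1)[C@@H]1OC(=O)C(c5ccccc5)O[C@@H]21 | intermediate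
9 | 6-bromo derivative of 8 (Br on ring A, para to O1) | O(Cc5ccccc5)c1c(Br)cc2c(c1OCc5ccccc5)O[C@H](c1ccc(OCc5ccccc5)cc1)[C@@H]1OC(=O)C(c5ccccc5)O[C@@H]21 | intermediate
10 | (2R,3S,4S)-7,8-bis(benzyloxy)-2-[4-(benzyloxy)phenyl]-4-[(2,6-dimethylphenyl)sulfanyl]chroman-3-yl 2-hydroxy-2-phenylacetate (2,3-cis-3,4-trans; the descriptor at C3 changes only because of sulfur) | O(Cc5ccccc5)c1ccc2c(c1OCc5ccccc5)O[C@H](c1ccc(OCc5ccccc5)cc1)[C@H](OC(=O)C(O)c5ccccc5)[C@H]2Sc1c(C)cccc1C | intermediate
11 | dimer bis-mandelate: upper unit (2R,3R,4S), 6-bromo, 3-O-mandeloyl, bonded from C4 to C6 of the lower unit (2R,3S,4S), 4-[(2,6-dimethylphenyl)sulfanyl], 3-O-mandeloyl; all six phenols as benzyl ethers | O(Cc5ccccc5)c1ccc([C@H]2Oc3c(cc(Br)c(OCc5ccccc5)c3OCc5ccccc5)[C@H](c3cc4c(c(OCc5ccccc5)c3OCc5ccccc5)O[C@H](c3ccc(OCc5ccccc5)cc3)[C@H](OC(=O)C(O)c5ccccc5)[C@H]4Sc3c(C)cccc3C)[C@H]2OC(=O)C(O)c5ccccc5)cc1 | intermediate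
12 | dimer diol: as 11 with both 3-hydroxyls free | O(Cc5ccccc5)c1ccc([C@H]2Oc3c(cc(Br)c(OCc5ccccc5)c3OCc5ccccc5)[C@H](c3cc4c(c(OCc5ccccc5)c3OCc5ccccc5)O[C@H](c3ccc(OCc5ccccc5)cc3)[C@H](O)[C@H]4Sc3c(C)cccc3C)[C@H]2O)cc1 | intermediate
13 | hexa-O-benzyl-6-bromo dimer: upper (2R,3R,4S)-3-ol, lower (2R,3R,4S)-3,4-diol | O(Cc5ccccc5)c1ccc([C@H]2Oc3c(cc(Br)c(OCc5ccccc5)c3OCc5ccccc5)[C@H](c3cc4c(c(OCc5ccccc5)c3OCc5ccccc5)O[C@H](c3ccc(OCc5ccccc5)cc3)[C@H](O)[C@H]4O)[C@H]2O)cc1 | intermediate
14 | (2R,3R,4S)-2-(4-hydroxyphenyl)-4-[(2R,3R,4S)-3,4,7,8-tetrahydroxy-2-(4-hydroxyphenyl)chroman-6-yl]chromane-3,7,8-triol (both units 2,3-cis-3,4-trans) | Oc1ccc([C@H]2Oc3c(ccc(O)c3O)[C@H](c3cc4c(c(O)c3O)O[C@H](c3ccc(O)cc3)[C@H](O)[C@H]4O)[C@H]2O)cc1 | target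

**Step count:** 9 steps in total. Longest linear sequence: 7 steps (1 → 2 → 8 → 9 or 10 → 11 → 12 → 13 → 14).

**Steps most likely to fail**

Step 3 (labelled step). What may go wrong:
- acyl transfer from the enol ester to the hemiacetal hydroxyl outrunning dehydration to the quinone methide;
- a stepwise addition with bond rotation in the benzylic cation, eroding the 2,3-cis relationship;
- cycloaddition through the endo (cis-fusing) array, which would reverse the facial sense.

Fallback (known reactions only), setting out from 2 and returning at 12. Amine-catalysed domino oxa-Michael/aldol condensation of 2 with (E)-3-[4-(benzyloxy)phenyl]prop-2-enal ((S)-2-[diphenyl(trimethylsilyloxy)methyl]pyrrolidine, 2-nitrobenzoic acid, toluene, rt) closes the same O1–C2 bond under catalyst control and should give (R)-7,8-bis(benzyloxy)-2-[4-(benzyloxy)phenyl]-2H-chromene-3-carbaldehyde F1. Weitz–Scheffer epoxidation (H2O2, NaOH, MeOH, 0 °C) anti to the 2-aryl group gives the 3,4-epoxy-3-carbaldehyde F2. Acid-catalysed methanolysis (camphorsulfonic acid, MeOH, 0 °C) opens the epoxide at benzylic C4 to the 3-hydroxy-4-methoxy-3-carbaldehyde F3. NaIO4 (THF/H2O) cleaves the α-hydroxy aldehyde to the 4-methoxyflavan-3-one F4. LiBH(s-Bu)3 (THF, −78 °C) delivers hydride anti to the 2-aryl group to give the 2,3-cis 4-methoxyflavan-3-ol F5. NBS converts part of F5 into its 6-bromo derivative F6, and 2,6-dimethylbenzenethiol/BF3·OEt2 converts the rest into the 3,4-trans 4-thioether F7. BF3·OEt2-mediated coupling of F6 with F7 (C4 of F6 to C6 of F7) gives 12.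

Step 6. What may go wrong: C–C bond formation by the weakly nucleophilic tri-oxygenated ring A of 10 is too slow, so that proton loss from the C4 cation, reversible O-alkylation and slow activation of the thioether take over.

Fallback, setting out from 9 and returning at 11: the nucleophile is made an aryl trifluoroborate that reacts by ipso substitution at C6. Miyaura borylation of 9 (bis(pinacolato)diboron, KOAc, PdCl2[Ph2P(C5H4)Fe(C5H4)PPh2], dioxane, 80 °C) gives the 6-(pinacolatoboryl) cycloadduct F8. Thiolysis as in step 5 gives the 6-boryl 4-thioether mandelate F9. KHF2 (MeOH/H2O) gives the potassium trifluoroborate F10. BF3·OEt2-promoted reaction of F10 with 9 (CH2Cl2, −78 → −30 °C) joins C4 of 9 to the boron-bearing C6 and gives 11.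

Step 9. What may go wrong: reductive loss of the benzylic 4-hydroxyl of the lower unit (C–O hydrogenolysis), or its ionisation by the HBr formed, followed by self-condensation.

Fallback, setting out from 12 and returning at 14: the 4-hydroxyl is unveiled only after the hydrogenation, through a ring A para-quinone methide. Oxidation of 12 (m-chloroperbenzoic acid, CH2Cl2, 0 °C) gives the 4-[(2,6-dimethylphenyl)sulfonyl] hexabenzyl ether F11. Hydrogenolysis (H2, Pd(OH)2/C, Et3N, THF/MeOH) gives the free phenolic sulfone F12. In degassed dilute aqueous NaHCO3/THF the 7-phenoxide of the lower unit expels the sulfinate from C4 and water adds anti to the 3-OH to give 14.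

**Further compounds**
F1 | step 3 | (R)-7,8-bis(benzyloxy)-2-[4-(benzyloxy)phenyl]-2H-chromene-3-carbaldehyde | O=CC1=Cc2ccc(OCc5ccccc5)c(OCc5ccccc5)c2O[C@@H]1c1ccc(OCc5ccccc5)cc1
F2 | step 3 | 3,4-epoxy-7,8-bis(benzyloxy)-2-[4-(benzyloxy)phenyl]chromane-3-carbaldehyde, epoxide trans to the 2-aryl group | O(Cc5ccccc5)c1ccc2c(c1OCc5ccccc5)O[C@H](c1ccc(OCc5ccccc5)cc1)[C@@]1(C=O)O[C@@H]21
F3 | step 3 | (2R,3S,4R)-7,8-bis(benzyloxy)-2-[4-(benzyloxy)phenyl]-3-hydroxy-4-methoxychromane-3-carbaldehyde (C4 drawn as the inversion product; its configuration is not relied on) | O(Cc5ccccc5)c1ccc2c(c1OCc5ccccc5)O[C@H](c1ccc(OCc5ccccc5)cc1)[C@](O)(C=O)[C@@H]2OC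
F4 | step 3 | (2R,4R)-7,8-bis(benzyloxy)-2-[4-(benzyloxy)phenyl]-4-methoxychroman-3-one | O(Cc5ccccc5)c1ccc2c(c1OCc5ccccc5)O[C@H](c1ccc(OCc5ccccc5)cc1)C(=O)[C@@H]2OC
F5 | step 3 | (2R,3R,4R)-7,8-bis(benzyloxy)-2-[4-(benzyloxy)phenyl]-4-methoxychroman-3-ol (2,3-cis) | O(Cc5ccccc5)c1ccc2c(c1OCc5ccccc5)O[C@H](c1ccc(OCc5ccccc5)cc1)[C@H](O)[C@@H]2OC
F6 | step 3 | 6-bromo derivative of F5 | O(Cc5ccccc5)c1c(Br)cc2c(c1OCc5ccccc5)O[C@H](c1ccc(OCc5ccccc5)cc1)[C@H](O)[C@@H]2OC
F7 | step 3 | (2R,3S,4S)-7,8-bis(benzyloxy)-2-[4-(benzyloxy)phenyl]-4-[(2,6-dimethylphenyl)sulfanyl]chroman-3-ol (2,3-cis-3,4-trans) | O(Cc5ccccc5)c1ccc2c(c1OCc5ccccc5)O[C@H](c1ccc(OCc5ccccc5)cc1)[C@H](O)[C@H]2Sc1c(C)cccc1C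
F8 | step 6 | 6-(4,4,5,5-tetramethyl-1,3,2-dioxaborolan-2-yl) analogue of 9 (boron in place of bromine) | O(Cc5ccccc5)c1c(B6OC(C)(C)C(C)(C)O6)cc2c(c1OCc5ccccc5)O[C@H](c1ccc(OCc5ccccc5)cc1)[C@@H]1OC(=O)C(c5ccccc5)O[C@@H]21
F9 | step 6 | 6-(pinacolatoboryl) analogue of 10 | O(Cc5ccccc5)c1c(B6OC(C)(C)C(C)(C)O6)cc2c(c1OCc5ccccc5)O[C@H](c1ccc(OCc5ccccc5)cc1)[C@H](OC(=O)C(O)c5ccccc5)[C@H]2Sc1c(C)cccc1C
F10 | step 6 | potassium trifluoroborate at C6 of 10 | [K+].O(Cc5ccccc5)c1c([B-](F)(F)F)cc2c(c1OCc5ccccc5)O[C@H](c1ccc(OCc5ccccc5)cc1)[C@H](OC(=O)C(O)c5ccccc5)[C@H]2Sc1c(C)cccc1C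
F11 | step 9 | sulfone of 12: lower C4 carries (2,6-dimethylphenyl)sulfonyl | O(Cc5ccccc5)c1ccc([C@H]2Oc3c(cc(Br)c(OCc5ccccc5)c3OCc5ccccc5)[C@H](c3cc4c(c(OCc5ccccc5)c3OCc5ccccc5)O[C@H](c3ccc(OCc5ccccc5)cc3)[C@H](O)[C@H]4S(=O)(=O)c3c(C)cccc3C)[C@H]2O)cc1
F12 | step 9 | free phenolic sulfone: 14 with (2,6-dimethylphenyl)sulfonyl in place of the lower 4-OH | Oc1ccc([C@H]2Oc3c(ccc(O)c3O)[C@H](c3cc4c(c(O)c3O)O[C@H](c3ccc(O)cc3)[C@H](O)[C@H]4S(=O)(=O)c3c(C)cccc3C)[C@H]2O)cc1
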